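## Retrosynthetic overview

1. The target comes from a bicyclic 2,4-diol that already carries the C6 4-acetoxybenzoate, by O-acetylation at C2 and unmasking of the phenol.
2. The bicyclic diol comes from an acyclic, farnesane-type β-hydroxy ketone (E C5=C1 alkene, (Z)-2-ethoxydiene terminus) by one cationic bicyclisation that makes the two bonds the terpene cyclase makes from farnesyl diphosphate, C4–C5 and C1–C10. It runs from the oxygenated tail: a chelated Prins closure forms the five-membered ring first, then enol-ether capture of the C1 cation closes the seven-membered ring in the same flask.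
3. The acyclic precursor comes from a reagent-controlled boron aldol of 3-methylbutan-2-one with a (2E,5Z)-trienal, which sets C2.
4. The trienal comes from prenal and propyne (asymmetric alkynylation sets C6) by trans-hydroalumination/iodination (Z alkene), acylation, allylic oxidation of the E methyl group and coupling with a 1-ethoxyvinyl stannane.

Skeletal atoms carry daucane numbers: C1 (quaternary, methyl), C2 (OAc), C3, C4 (OH, isopropyl), C5 (ring-fusion H), C6 (aroyloxy), C7=C8 (methyl on C8), C9 (C=O), C10.

Assumption: the antipodes of the two chiral reagents (ProPhenol in step 1, Ipc2BCl in step 6) are written from the accepted facial models as recalled; the sense is checked by Mosher ester analysis of the two carbinols and the enantiomeric reagent is used if it is the reverse.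

## Route

Step 1
Reactants: 1 3-methylbut-2-enal (prenal); 2 propyne
Product: 4 (4S)-2-methylhept-2-en-5-yn-4-ol, via methyl(prop-1-ynyl)zinc 3 (not isolated)
Conditions: Me2Zn (3 equiv), (R,R)-ProPhenol (2,6-bis[[(2R)-2-(hydroxydiphenylmethyl)pyrrolidin-1-yl]methyl]-4-methylphenol, 10 mol%), Ph3PO (20 mol%), PhMe, 0 °C
Reagents that add atoms: none
Why: Trost's dinuclear zinc–ProPhenol asymmetric alkynylation (1,2-addition of a zinc acetylide to an enal) sets the C6 carbinol centre by reagent control.

Step 2
Reactants: 4 (4S)-2-methylhept-2-en-5-yn-4-ol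
Product: 6 (4S,5Z)-6-iodo-2-methylhepta-2,5-dien-4-ol, via cyclic sodium alkenylalanate 5 (not isolated)
Conditions: NaAlH2(OCH2CH2OMe)2 (Red-Al, 1.6 equiv), THF, 0 °C to rt; then I2, THF, −78 to 0 °C
Reagents that add atoms: iodine, II
Why: Hydroxyl-directed trans-hydroalumination of the propargylic alcohol puts aluminium on the distal alkyne carbon in a five-membered alanate, and iodinolysis with retention gives the (Z)-vinyl iodide, fixing the cis C7=C8 geometry needed inside the seven-membered ring without touching the stereocentre.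

Step 3
Reactants: 6 (4S,5Z)-6-iodo-2-methylhepta-2,5-dien-4-ol; 7 4-(acetyloxy)benzoyl chloride
Product: 8 (4S,5Z)-6-iodo-2-methylhepta-2,5-dien-4-yl 4-(acetyloxy)benzoate
Conditions: pyridine (2 equiv), 4-(dimethylamino)pyridine (5 mol%), CH2Cl2, 0 °C to rt
Reagents that add atoms: none
Why: Nucleophilic-catalysed acylation installs the masked 4-hydroxybenzoate early, so the C6 oxygen is never free next to the later Z-enone unit (no furan formation) and is protected from the oxidant of the next step; no stereocentre is affected.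

Step 4
Reactants: 8 (4S,5Z)-6-iodo-2-methylhepta-2,5-dien-4-yl 4-(acetyloxy)benzoate
Product: 10 (2E,4S,5Z)-6-iodo-2-methyl-1-oxohepta-2,5-dien-4-yl 4-(acetyloxy)benzoate, via allylic alcohol 9 (not isolated)
Conditions: SeO2 (1.5 equiv), 1,4-dioxane, 80 °C
Reagents that add atoms: selenium dioxide, O=[Se]=O
Why: Riley allylic oxidation (ene reaction, then [2,3]-sigmatropic shift) attacks the more substituted end of the electron-richer prenyl alkene and selects its (E)-methyl group, giving the (E)-enal through the allylic alcohol while the deactivated iodoalkene and the C6 centre are left alone.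

Step 5
Reactants: 10 (2E,4S,5Z)-6-iodo-2-methyl-1-oxohepta-2,5-dien-4-yl 4-(acetyloxy)benzoate; 11 tributyl(1-ethoxyethenyl)stannane
Product: 13 (2E,4R,5Z)-7-ethoxy-2,6-dimethyl-1-oxoocta-2,5,7-trien-4-yl 4-(acetyloxy)benzoate, via 1-ethoxyethenylcopper 12 (not isolated)
Conditions: CuTC (CuO2CC4H3S, monovalent copper thiophene-2-carboxylate, 1.5 equiv), NMP, 0 °C to rt
Reagents that add atoms: none
Why: The Liebeskind–Allred copper-mediated Stille-type coupling joins the two vinyl partners with retention of the Z geometry and uses no palladium, so the bis-allylic ester cannot ionise to a π-allyl complex (the descriptor at the carbinol carbon changes from S to R only through the priority change).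

Step 6
Reactants: 13 (2E,4R,5Z)-7-ethoxy-2,6-dimethyl-1-oxoocta-2,5,7-trien-4-yl 4-(acetyloxy)benzoate; 14 3-methylbutan-2-one
Product: 17 (3Z,5S,6E,8R)-2-ethoxy-8-hydroxy-3,7,11-trimethyl-10-oxododeca-1,3,6-trien-5-yl 4-(acetyloxy)benzoate, via enol diisopinocampheylborinate 15 (not isolated), via boron aldolate 16 (not isolated)
Conditions: (−)-Ipc2BCl (1.3 equiv), Et3N, Et2O, −78 °C; then 13, −78 to −20 °C; then H2O2, MeOH, pH 7 buffer (NaH2PO4/Na2HPO4), 0 °C
Reagents that add atoms: none
Why: The Paterson aldol of the kinetic diisopinocampheylboron enolate of the methyl ketone adds 1,2 to the re face of the enal and sets C2 as R under reagent control; the remote C6 centre exerts little bias and the minor diastereomer is removed by chromatography on base-washed silica.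

Step 7
Reactants: 17 (3Z,5S,6E,8R)-2-ethoxy-8-hydroxy-3,7,11-trimethyl-10-oxododeca-1,3,6-trien-5-yl 4-(acetyloxy)benzoate
Product: 20 (1R,3R,3aR,4R,8aS)-1,3-dihydroxy-6,8a-dimethyl-7-oxo-3-(propan-2-yl)-1,2,3,3a,4,7,8,8a-octahydroazulen-4-yl 4-(acetyloxy)benzoate, via dichloroaluminium alkoxide chelate 18 (not isolated), via oxocarbenium aluminate zwitterion 19 (not isolated)
Conditions: MeAlCl2 (2.2 equiv), CH2Cl2 (0.005 M), −78 to −30 °C; aq NaHCO3
Reagents that add atoms: none
Why: Proposed new method: MeAlCl2 turns the C2 hydroxyl into a dichloroaluminium alkoxide that chelates and activates the C4 ketone, the E C5=C1 alkene attacks it through C5 in a 5-endo Prins closure (the chelate forces O4 cis to O2, hence H5 cis to both oxygens and the isopropyl group cis to C6), and the developing tertiary C1 cation is captured on the opposite alkene face by the terminal carbon of the 2-ethoxydiene, which sits below the alkene in the allylic-strain-minimised conformer of the (S)-configured C6 centre, so that anti addition across the E alkene gives the trans ring fusion and hydrolysis of the oxocarbenium ion gives the enone; the closest known reactions are Snider's MeAlCl2-induced zwitterionic Prins cyclisations of γ,δ-unsaturated ketones, chelation-controlled additions to β-oxygenated carbonyl compounds and cation–olefin cyclisations terminated by enol ethers.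

Step 8
Reactants: 20 (1R,3R,3aR,4R,8aS)-1,3-dihydroxy-6,8a-dimethyl-7-oxo-3-(propan-2-yl)-1,2,3,3a,4,7,8,8a-octahydroazulen-4-yl 4-(acetyloxy)benzoate
Product: 22 (1R,3R,3aR,4R,8aS)-1-(acetyloxy)-3-hydroxy-6,8a-dimethyl-7-oxo-3-(propan-2-yl)-1,2,3,3a,4,7,8,8a-octahydroazulen-4-yl 4-hydroxybenzoate (target), via diacetate 21 (not isolated)
Conditions: Ac2O (1.5 equiv), 4-(dimethylamino)pyridine (10 mol%), pyridine, CH2Cl2, rt; concentrate; then K2CO3 (0.2 equiv), MeOH, 0 °C, 20 min
Reagents that add atoms: acetic anhydride, CC(=O)OC(C)=O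
Why: Nucleophilic-catalysed acetylation takes the secondary C2 hydroxyl and leaves the hindered tertiary C4 hydroxyl, and brief carbonate-catalysed transesterification then removes only the much more reactive aryl acetate, leaving the alkyl acetate, the aroyl ester and every stereocentre intact.

## Compound list

1 | 3-methylbut-2-enal (prenal) | CC(C)=CC=O | starting material
2 | propyne | CC#C | starting material
3 | methyl(prop-1-yn-1-yl)zinc | C[Zn]C#CC | intermediate
4 | (4S)-2-methylhept-2-en-5-yn-4-ol | CC(C)=C[C@H](O)C#CC | intermediate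
5 | sodium (5S)-2,2-bis(2-methoxyethoxy)-3-methyl-5-(2-methylprop-1-enyl)-2,5-dihydro-1,2-oxaluminol-2-uide (cyclic alkenylalanate) | CC(C)=C[C@H]1C=C(C)[Al-](OCCOC)(OCCOC)O1.[Na+] | intermediate
6 | (4S,5Z)-6-iodo-2-methylhepta-2,5-dien-4-ol | CC(C)=C[C@H](O)/C=C(\I)C | intermediate
7 | 4-(acetyloxy)benzoyl chloride | CC(=O)Oc1ccc(cc1)C(Cl)=O | starting material
8 | (4S,5Z)-6-iodo-2-methylhepta-2,5-dien-4-yl 4-(acetyloxy)benzoate | CC(C)=C[C@H](OC(=O)c1ccc(OC(C)=O)cc1)/C=C(\I)C | intermediate
9 | (2E,4S,5Z)-1-hydroxy-6-iodo-2-methylhepta-2,5-dien-4-yl 4-(acetyloxy)benzoate | OC/C(C)=C/[C@H](OC(=O)c1ccc(OC(C)=O)cc1)/C=C(\I)C | intermediate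
10 | (2E,4S,5Z)-6-iodo-2-methyl-1-oxohepta-2,5-dien-4-yl 4-(acetyloxy)benzoate | O=C/C(C)=C/[C@H](OC(=O)c1ccc(OC(C)=O)cc1)/C=C(\I)C | intermediate
11 | tributyl(1-ethoxyethenyl)stannane | CCCC[Sn](CCCC)(CCCC)C(=C)OCC | starting material
12 | (1-ethoxyethenyl)copper | C=C(OCC)[Cu] | intermediate
13 | (2E,4R,5Z)-7-ethoxy-2,6-dimethyl-1-oxoocta-2,5,7-trien-4-yl 4-(acetyloxy)benzoate | O=C/C(C)=C/[C@H](OC(=O)c1ccc(OC(C)=O)cc1)/C=C(\C(OCC)=C)C | intermediate
14 | 3-methylbutan-2-one | CC(=O)C(C)C | starting material
15 | [(3-methylbut-1-en-2-yl)oxy]bis[(−)-isopinocampheyl]borane (enol borinate; isopinocampheyl groups from (+)-α-pinene) | CC(C)C(=C)OB([C@H]1[C@H](C)[C@H]2C[C@@H](C1)C2(C)C)[C@H]1[C@H](C)[C@H]2C[C@@H](C1)C2(C)C | intermediate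
16 | O-bis[(−)-isopinocampheyl]boryl aldolate of 17 | CC(C)C(=O)C[C@@H](OB([C@H]1[C@H](C)[C@H]2C[C@@H](C1)C2(C)C)[C@H]1[C@H](C)[C@H]2C[C@@H](C1)C2(C)C)/C(C)=C/[C@H](OC(=O)c1ccc(OC(C)=O)cc1)/C=C(\C(OCC)=C)C | intermediate
17 | (3Z,5S,6E,8R)-2-ethoxy-8-hydroxy-3,7,11-trimethyl-10-oxododeca-1,3,6-trien-5-yl 4-(acetyloxy)benzoate | CC(C)C(=O)C[C@@H](O)/C(C)=C/[C@H](OC(=O)c1ccc(OC(C)=O)cc1)/C=C(\C(OCC)=C)C | intermediate
18 | O8-dichloroaluminium alkoxide of 17, chelated to the C10 ketone | CC(C)C(=O)C[C@@H](O[Al](Cl)Cl)/C(C)=C/[C@H](OC(=O)c1ccc(OC(C)=O)cc1)/C=C(\C(OCC)=C)C | intermediate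
19 | bicyclic O-ethyl oxocarbenium dichloroaluminate zwitterion (cyclised skeleton, O2 and O4 bridged by AlCl2, C9 as C=O(+)Et) | Cl[Al-]1(Cl)O[C@@H]2C[C@@](O1)(C(C)C)[C@H]3[C@H](OC(=O)c4ccc(OC(C)=O)cc4)C=C(C)C(=[O+]CC)C[C@]23C | intermediate
20 | (1R,3R,3aR,4R,8aS)-1,3-dihydroxy-6,8a-dimethyl-7-oxo-3-(propan-2-yl)-1,2,3,3a,4,7,8,8a-octahydroazulen-4-yl 4-(acetyloxy)benzoate | O[C@@H]1C[C@@](O)(C(C)C)[C@H]2[C@H](OC(=O)c3ccc(OC(C)=O)cc3)C=C(C)C(=O)C[C@]12C | intermediate
21 | (1R,3R,3aR,4R,8aS)-1-(acetyloxy)-3-hydroxy-6,8a-dimethyl-7-oxo-3-(propan-2-yl)-1,2,3,3a,4,7,8,8a-octahydroazulen-4-yl 4-(acetyloxy)benzoate | CC(=O)O[C@@H]1C[C@@](O)(C(C)C)[C@H]2[C@H](OC(=O)c3ccc(OC(C)=O)cc3)C=C(C)C(=O)C[C@]12C | intermediate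
22 | (1R,3R,3aR,4R,8aS)-1-(acetyloxy)-3-hydroxy-6,8a-dimethyl-7-oxo-3-(propan-2-yl)-1,2,3,3a,4,7,8,8a-octahydroazulen-4-yl 4-hydroxybenzoate | CC(=O)O[C@@H]1C[C@@](O)(C(C)C)[C@H]2[C@H](OC(=O)c3ccc(O)cc3)C=C(C)C(=O)C[C@]12C | target

## Step count and risk

Total steps: 8. Longest linear sequence: 8.

**Step 7 (bicyclisation) is the most likely to fail.** The ketone must react with an alkene that two allylic oxygens make less nucleophilic. The C1 cation can also lose a proton from its methyl group (ene product), undergo a 1,2-hydride shift, or be outrun by ionisation of the bis-allylic ester; the ring fusion could come out cis and the C4 centre epimeric if chelation is incomplete.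

**Step 4 (allylic oxidation) is second.** Yields of Riley oxidations next to an allylic ester are moderate, and the hot, slightly acidic medium may ionise the bis-allylic ester or oxidise the methyl group of the iodoalkene. The fallback sets out from 8 and comes back at 10; it cleaves the prenyl alkene instead of oxidising its methyl group. Ozone (CH2Cl2/MeOH, pyridine, −78 °C, stopped at a Sudan red end-point, then Me2S) attacks only the electron-rich trisubstituted alkene and gives (2R,3Z)-4-iodo-1-oxopent-3-en-2-yl 4-(acetyloxy)benzoate F1. This epimerisable α-acyloxy aldehyde is used crude at once in a Wittig reaction with Ph3P=C(CH3)CHO (benzene, 50 °C), whose stabilised ylide gives the (E)-enal 10.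

**Step 6 (aldol) is third.** Diisopinocampheylboron aldols of methyl ketones give only moderate selectivity (a diastereomer ratio near 9:1 is expected here), and the partner carries an acid-labile enol ether and an aryl acetate that the oxidative work-up may partly cleave (harmless, since step 8 re-acetylates and then unmasks the phenol). The fallback sets out from 14 and comes back at 17; it moves stereocontrol from a stoichiometric chiral boron enolate to a catalytic Lewis-base-activated Mukaiyama aldol. LDA and Me3SiCl (THF, −78 °C) give 3-methyl-2-(trimethylsilyloxy)but-1-ene F2. This adds to 13 under Denmark's conditions (SiCl4, 5 mol% of the binaphthyldiamine-derived bisphosphoramide, iPr2NEt, CH2Cl2, −78 °C) through an open transition state at a chiral trichlorosilyl cation, giving 17 after aqueous NaHCO3 work-up; the catalyst antipode is chosen for re-face attack.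

Further compounds
F1 | step 4 | (2R,3Z)-4-iodo-1-oxopent-3-en-2-yl 4-(acetyloxy)benzoate | O=C[C@H](OC(=O)c1ccc(OC(C)=O)cc1)/C=C(\I)C
F2 | step 6 | 3-methyl-2-(trimethylsilyloxy)but-1-ene | CC(C)C(=C)O[Si](C)(C)C
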